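Ring C (rings lettered A, the 2,4,6-trihydroxyphenyl end, to G) carries oxygen on C1, C3, C4, C5 and C6 and hydrogen only on C2. It is disconnected across C1–C2 to a squarate-derived cyclobutenone whose four ring carbons become C1, C6, C5 and C4 and whose 1-methoxyvinyl group supplies C3 and C2. Heating this precursor, a 2-aryloxy-3,4-dimethoxy-4-(1-methoxyvinyl)cyclobutenone already carrying the permethylated DEFG tetramer on the future C6 oxygen, opens the four-membered ring to a dienylketene that closes to ring C and leaves C1–OH as the only free phenol, the site where ring B is then attached. The diaryl ethers elsewhere come from copper couplings of formyl-activated building blocks and Baeyer–Villiger oxidation.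

Key step: step 9

Assumption (chemistry): the aryl squarate is made from squaric acid dichloride, because an aryl vinylogous ester is an activated ester that alkoxide exchange on a dialkyl squarate would not deliver; the target is achiral, so the one stereocentre of the cyclobutenone is carried as the racemate. "Ar" below is the aryl group of DEFG phenol 13.

Step 1
Reactants: 1 syringaldehyde; 2 3,4,5-trimethoxyphenylboronic acid
Product: 3 FG aldehyde [3,5-dimethoxy-4-(3,4,5-trimethoxyphenoxy)benzaldehyde]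
Conditions: Cu(OAc)2 (20 mol %), pyridine, 4 Å MS, CH2Cl2, O2 (1 atm), rt
Reagents that add atoms: none
Why: Chan–Lam O-arylation couples a 2,6-dimethoxyphenol with an electron-rich arylboronic acid at room temperature and leaves the aldehyde untouched.

Step 2
Reactants: 3 FG aldehyde
Product: 5 FG phenol [3,5-dimethoxy-4-(3,4,5-trimethoxyphenoxy)phenol], via FG formate 4 (not isolated)
Conditions: mCPBA, CH2Cl2, 0 °C to rt; then K2CO3 (cat.), MeOH, rt
Reagents that add atoms: mCPBA, O=C(OO)c1cccc(Cl)c1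
Why: Baeyer–Villiger oxidation of a benzaldehyde carrying a para-aryloxy donor migrates the aryl group to give the aryl formate, and methanolysis of this labile ester releases the phenol.

Step 3
Reactants: 5 FG phenol; 6 2-bromo-3,4,5-trimethoxybenzaldehyde
Product: 7 EFG aldehyde [2-[3,5-dimethoxy-4-(3,4,5-trimethoxyphenoxy)phenoxy]-3,4,5-trimethoxybenzaldehyde]
Conditions: CuI (10 mol %), picolinic acid (20 mol %), K3PO4, DMSO, 90 °C
Reagents that add atoms: none
Why: Ullmann-type diaryl ether coupling of an unhindered, electron-rich phenol with an aryl bromide that is activated by its ortho-formyl group.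

Step 4
Reactants: 7 EFG aldehyde
Product: 9 EFG phenol [2-[3,5-dimethoxy-4-(3,4,5-trimethoxyphenoxy)phenoxy]-3,4,5-trimethoxyphenol], via EFG formate 8 (not isolated)
Conditions: mCPBA, CH2Cl2, 0 °C to rt; then K2CO3 (cat.), MeOH, rt
Reagents that add atoms: mCPBA, O=C(OO)c1cccc(Cl)c1
Why: Baeyer–Villiger oxidation with aryl migration is favoured by the ortho-aryloxy and para-methoxy donors, and methanolysis of the formate gives the ring E phenol.

Step 5
Reactants: 9 EFG phenol; 10 3-bromo-4,5-dimethoxybenzaldehyde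
Product: 11 DEFG aldehyde [3-{2-[3,5-dimethoxy-4-(3,4,5-trimethoxyphenoxy)phenoxy]-3,4,5-trimethoxyphenoxy}-4,5-dimethoxybenzaldehyde]
Conditions: CuI (10 mol %), picolinic acid (20 mol %), K3PO4, DMSO, 100 °C
Reagents that add atoms: none
Why: Ullmann-type diaryl ether coupling under conditions developed for ortho-substituted partners, here a phenol with one ortho-aryloxy group and a bromide with one ortho-methoxy group.

Step 6
Reactants: 11 DEFG aldehyde
Product: 13 DEFG phenol [3-{2-[3,5-dimethoxy-4-(3,4,5-trimethoxyphenoxy)phenoxy]-3,4,5-trimethoxyphenoxy}-4,5-dimethoxyphenol; ArOH], via DEFG formate 12 (not isolated)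
Conditions: mCPBA, CH2Cl2, 0 °C to rt; then K2CO3 (cat.), MeOH, rt
Reagents that add atoms: mCPBA, O=C(OO)c1cccc(Cl)c1
Why: Baeyer–Villiger oxidation of a benzaldehyde with a para-methoxy donor, as in the conversion of 3,4,5-trimethoxybenzaldehyde into its phenol, followed by formate methanolysis.

Step 7
Reactants: 13 DEFG phenol; 14 squaric acid dichloride (3,4-dichlorocyclobut-3-ene-1,2-dione)
Product: 16 mixed squarate [3-(ArO)-4-methoxycyclobut-3-ene-1,2-dione], via chloro squarate 15 (not isolated)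
Conditions: 14 (3 equiv), 2,6-lutidine, CH2Cl2, −78 to 0 °C; then MeOH, 2,6-lutidine, 0 °C
Reagents that add atoms: methanol, CO
Why: Addition–elimination of the phenol on the vinylogous acid chloride, with excess dichloride suppressing double arylation, is followed by the same substitution of the remaining C–Cl by methanol under conditions too mild to exchange the aryloxy group.

Step 8
Reactants: 16 mixed squarate; 17 methyl vinyl ether
Product: 20 racemic 2-(ArO)-3,4-dimethoxy-4-(1-methoxyvinyl)cyclobut-2-en-1-one, via 1-methoxyvinyllithium 18 (not isolated), via lithium alkoxide 19 (not isolated)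
Conditions: 17 (excess), t-BuLi, THF, −78 to 0 °C; add to 16, THF, −78 °C; then MeOTf, −78 to 0 °C
Reagents that add atoms: methyl triflate, COS(=O)(=O)C(F)(F)F
Why: 1,2-Addition of an α-alkoxyvinyllithium to a squarate ester and O-methylation of the resulting alkoxide should occur at the carbonyl next to the methoxy-bearing carbon, since its vinylogous donor is the weaker aryloxy group while the other carbonyl is deactivated by the methoxy group and shielded by the tetramer; the new quaternary stereocentre forms as a racemate.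

Step 9
Reactants: 20 racemic 2-(ArO)-3,4-dimethoxy-4-(1-methoxyvinyl)cyclobut-2-en-1-one
Product: 23 CDEFG phenol [2-(ArO)-3,4,5-trimethoxyphenol], via dienylketene 21 (not isolated), via cyclohexadienone 22 (not isolated)
Conditions: toluene (dilute, degassed, base-washed glassware), 110 °C, argon
Reagents that add atoms: none
Why: Thermal conrotatory 4π opening of the cyclobutenone breaks the bond between the carbonyl carbon and the quaternary carbon and gives dienylketene 21, whose 6π electrocyclisation joins the ketene carbon to the vinyl CH2 (the C1–C2 bond of ring C) to give cyclohexadienone 22, which tautomerises to the phenol. The closest known reaction type is the Moore ring expansion of 4-alkenyl-4-alkoxycyclobutenones derived from squarate esters to polyoxygenated phenols. Ring C is closed in a disrotatory 6π electrocyclic mode with its five oxygen substituents already in place, and no stereocentre is formed because the racemic quaternary carbon becomes aromatic C4. The step needs the 1-methoxyvinyl group to turn inward so that it lies cis to the ketene, and this is secured by the methoxy group on the quaternary carbon, a donor that rotates outward in the ring opening. The substitution pattern was fixed in step 8, so the ketene carbon can only become C1–OH next to the C6 aryloxy group. Dilute, degassed, acid-free toluene should keep the ketene from bimolecular trapping and the enol ether from hydrolysis.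

Step 10
Reactants: 23 CDEFG phenol; 24 4-bromo-3,5-dimethoxybenzaldehyde
Product: 25 BCDEFG aldehyde [3,5-dimethoxy-4-[2-(ArO)-3,4,5-trimethoxyphenoxy]benzaldehyde]
Conditions: CuI (20 mol %), picolinic acid (40 mol %), K3PO4, DMSO, 105 °C
Reagents that add atoms: none
Why: Ullmann-type coupling under conditions suited to hindered diaryl ethers, in which the para-formyl group activates the doubly ortho-methoxylated C–Br bond, as 2-bromo-1,3,5-trimethoxybenzene is known to couple with phenols.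

Step 11
Reactants: 25 BCDEFG aldehyde
Product: 27 BCDEFG phenol [3,5-dimethoxy-4-[2-(ArO)-3,4,5-trimethoxyphenoxy]phenol], via BCDEFG formate 26 (not isolated)
Conditions: mCPBA, CH2Cl2, 0 °C to rt; then K2CO3 (cat.), MeOH, rt
Reagents that add atoms: mCPBA, O=C(OO)c1cccc(Cl)c1
Why: Baeyer–Villiger oxidation of the para-aryloxybenzaldehyde, the same transformation as in step 2, followed by formate methanolysis.

Step 12
Reactants: 27 BCDEFG phenol; 28 2-iodo-1,3,5-trimethoxybenzene
Product: 29 permethylated heptamer [2-{3,5-dimethoxy-4-[2-(ArO)-3,4,5-trimethoxyphenoxy]phenoxy}-1,3,5-trimethoxybenzene]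
Conditions: CuI (20 mol %), picolinic acid (40 mol %), K3PO4, DMSO, 100 °C
Reagents that add atoms: none
Why: Ullmann-type coupling of an unhindered, electron-rich phenol with the doubly ortho-substituted aryl iodide, the classical way to 2,4,6-trimethoxyphenyl ethers of the phlorethol type.

Step 13
Reactants: 29 permethylated heptamer
Product: 30 target heptamer CNP0130704.0
Conditions: BBr3 (excess), CH2Cl2, −78 °C to rt, argon; then H2O, 0 °C
Reagents that add atoms: none
Why: Lewis acid cleavage of aryl methyl ethers with BBr3 should remove all eighteen methyl groups while the diaryl ether bonds, which BBr3 does not cleave, stay intact.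

Compound list
1 | syringaldehyde (4-hydroxy-3,5-dimethoxybenzaldehyde) | COc1cc(C=O)cc(OC)c1O | starting material
2 | 3,4,5-trimethoxyphenylboronic acid | COc1cc(B(O)O)cc(OC)c1OC | starting material
3 | FG aldehyde, 3,5-dimethoxy-4-(3,4,5-trimethoxyphenoxy)benzaldehyde | O=Cc1cc(OC)c(Oc2cc(OC)c(OC)c(OC)c2)c(OC)c1 | intermediate
4 | FG formate, 3,5-dimethoxy-4-(3,4,5-trimethoxyphenoxy)phenyl formate | O=COc1cc(OC)c(Oc2cc(OC)c(OC)c(OC)c2)c(OC)c1 | intermediate
5 | FG phenol, 3,5-dimethoxy-4-(3,4,5-trimethoxyphenoxy)phenol | Oc1cc(OC)c(Oc2cc(OC)c(OC)c(OC)c2)c(OC)c1 | intermediate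
6 | 2-bromo-3,4,5-trimethoxybenzaldehyde | O=Cc1cc(OC)c(OC)c(OC)c1Br | starting material
7 | EFG aldehyde, 2-[3,5-dimethoxy-4-(3,4,5-trimethoxyphenoxy)phenoxy]-3,4,5-trimethoxybenzaldehyde | O=Cc1cc(OC)c(OC)c(OC)c1Oc1cc(OC)c(Oc2cc(OC)c(OC)c(OC)c2)c(OC)c1 | intermediate
8 | EFG formate, formate ester of 9 | O=COc1cc(OC)c(OC)c(OC)c1Oc1cc(OC)c(Oc2cc(OC)c(OC)c(OC)c2)c(OC)c1 | intermediate
9 | EFG phenol, 2-[3,5-dimethoxy-4-(3,4,5-trimethoxyphenoxy)phenoxy]-3,4,5-trimethoxyphenol | Oc1cc(OC)c(OC)c(OC)c1Oc1cc(OC)c(Oc2cc(OC)c(OC)c(OC)c2)c(OC)c1 | intermediate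
10 | 3-bromo-4,5-dimethoxybenzaldehyde | O=Cc1cc(Br)c(OC)c(OC)c1 | starting material
11 | DEFG aldehyde, 3-{2-[3,5-dimethoxy-4-(3,4,5-trimethoxyphenoxy)phenoxy]-3,4,5-trimethoxyphenoxy}-4,5-dimethoxybenzaldehyde | O=Cc1cc(OC)c(OC)c(Oc2cc(OC)c(OC)c(OC)c2Oc2cc(OC)c(Oc3cc(OC)c(OC)c(OC)c3)c(OC)c2)c1 | intermediate
12 | DEFG formate, formate ester of 13 | O=COc1cc(OC)c(OC)c(Oc2cc(OC)c(OC)c(OC)c2Oc2cc(OC)c(Oc3cc(OC)c(OC)c(OC)c3)c(OC)c2)c1 | intermediate
13 | DEFG phenol (ArOH), 3-{2-[3,5-dimethoxy-4-(3,4,5-trimethoxyphenoxy)phenoxy]-3,4,5-trimethoxyphenoxy}-4,5-dimethoxyphenol | Oc1cc(OC)c(OC)c(Oc2cc(OC)c(OC)c(OC)c2Oc2cc(OC)c(Oc3cc(OC)c(OC)c(OC)c3)c(OC)c2)c1 | intermediate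
14 | squaric acid dichloride, 3,4-dichlorocyclobut-3-ene-1,2-dione | O=C1C(Cl)=C(Cl)C1=O | starting material
15 | chloro squarate, 3-(ArO)-4-chlorocyclobut-3-ene-1,2-dione | O=C1C(=O)C(Oc2cc(OC)c(OC)c(Oc3cc(OC)c(OC)c(OC)c3Oc3cc(OC)c(Oc4cc(OC)c(OC)c(OC)c4)c(OC)c3)c2)=C1Cl | intermediate
16 | mixed squarate, 3-(ArO)-4-methoxycyclobut-3-ene-1,2-dione | COC1=C(Oc2cc(OC)c(OC)c(Oc3cc(OC)c(OC)c(OC)c3Oc3cc(OC)c(Oc4cc(OC)c(OC)c(OC)c4)c(OC)c3)c2)C(=O)C1=O | intermediate
17 | methyl vinyl ether | COC=C | starting material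
18 | 1-methoxyvinyllithium | [Li]C(=C)OC | intermediate
19 | lithium alkoxide of the 1,2-adduct, lithium 2-(ArO)-3-methoxy-4-(1-methoxyvinyl)-1-oxocyclobut-2-en-4-olate (racemic) | [Li+].C=C(OC)C1([O-])C(OC)=C(Oc2cc(OC)c(OC)c(Oc3cc(OC)c(OC)c(OC)c3Oc3cc(OC)c(Oc4cc(OC)c(OC)c(OC)c4)c(OC)c3)c2)C1=O | intermediate
20 | racemic 2-(ArO)-3,4-dimethoxy-4-(1-methoxyvinyl)cyclobut-2-en-1-one (key-step precursor; quaternary C4 unassigned, both enantiomers) | C=C(OC)C1(OC)C(OC)=C(Oc2cc(OC)c(OC)c(Oc3cc(OC)c(OC)c(OC)c3Oc3cc(OC)c(Oc4cc(OC)c(OC)c(OC)c4)c(OC)c3)c2)C1=O | intermediate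
21 | (Z)-dienylketene, 2-(ArO)-3,4,5-trimethoxyhexa-1,3,5-trien-1-one with the methoxyvinyl group cis to the ketene | O=C=C(Oc1cc(OC)c(OC)c(Oc2cc(OC)c(OC)c(OC)c2Oc2cc(OC)c(Oc3cc(OC)c(OC)c(OC)c3)c(OC)c2)c1)/C(OC)=C(OC)\C(OC)=C | intermediate
22 | cyclohexadienone, 2-(ArO)-3,4,5-trimethoxycyclohexa-2,4-dien-1-one | O=C1CC(OC)=C(OC)C(OC)=C1Oc1cc(OC)c(OC)c(Oc2cc(OC)c(OC)c(OC)c2Oc2cc(OC)c(Oc3cc(OC)c(OC)c(OC)c3)c(OC)c2)c1 | intermediate
23 | CDEFG phenol, 2-(ArO)-3,4,5-trimethoxyphenol (free hydroxyl on C1 of ring C) | Oc1cc(OC)c(OC)c(OC)c1Oc1cc(OC)c(OC)c(Oc2cc(OC)c(OC)c(OC)c2Oc2cc(OC)c(Oc3cc(OC)c(OC)c(OC)c3)c(OC)c2)c1 | intermediate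
24 | 4-bromo-3,5-dimethoxybenzaldehyde | O=Cc1cc(OC)c(Br)c(OC)c1 | starting material
25 | BCDEFG aldehyde, 3,5-dimethoxy-4-[2-(ArO)-3,4,5-trimethoxyphenoxy]benzaldehyde | O=Cc1cc(OC)c(Oc2cc(OC)c(OC)c(OC)c2Oc2cc(OC)c(OC)c(Oc3cc(OC)c(OC)c(OC)c3Oc3cc(OC)c(Oc4cc(OC)c(OC)c(OC)c4)c(OC)c3)c2)c(OC)c1 | intermediate
26 | BCDEFG formate, formate ester of 27 | O=COc1cc(OC)c(Oc2cc(OC)c(OC)c(OC)c2Oc2cc(OC)c(OC)c(Oc3cc(OC)c(OC)c(OC)c3Oc3cc(OC)c(Oc4cc(OC)c(OC)c(OC)c4)c(OC)c3)c2)c(OC)c1 | intermediate
27 | BCDEFG phenol, 3,5-dimethoxy-4-[2-(ArO)-3,4,5-trimethoxyphenoxy]phenol | Oc1cc(OC)c(Oc2cc(OC)c(OC)c(OC)c2Oc2cc(OC)c(OC)c(Oc3cc(OC)c(OC)c(OC)c3Oc3cc(OC)c(Oc4cc(OC)c(OC)c(OC)c4)c(OC)c3)c2)c(OC)c1 | intermediate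
28 | 2-iodo-1,3,5-trimethoxybenzene | COc1cc(OC)c(I)c(OC)c1 | starting material
29 | permethylated heptamer (eighteen methyl ethers), 2-{3,5-dimethoxy-4-[2-(ArO)-3,4,5-trimethoxyphenoxy]phenoxy}-1,3,5-trimethoxybenzene | COc1cc(OC)c(Oc2cc(OC)c(Oc3cc(OC)c(OC)c(OC)c3Oc3cc(OC)c(OC)c(Oc4cc(OC)c(OC)c(OC)c4Oc4cc(OC)c(Oc5cc(OC)c(OC)c(OC)c5)c(OC)c4)c3)c(OC)c2)c(OC)c1 | intermediate
30 | CNP0130704.0, the octadecahydroxy heptamer (achiral) | Oc1cc(O)c(Oc2cc(O)c(Oc3cc(O)c(O)c(O)c3Oc3cc(O)c(O)c(Oc4cc(O)c(O)c(O)c4Oc4cc(O)c(Oc5cc(O)c(O)c(O)c5)c(O)c4)c3)c(O)c2)c(O)c1 | target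

Total step count: 13 steps.
Longest linear sequence: 13 steps (1 to 30).

Steps most likely to fail

Step 8. The organolithium may attack the carbonyl flanking the aryloxy-bearing carbon, since the electronic bias between aryloxy and methoxy is only moderate, or may expel aryloxide by conjugate addition–elimination; either process erodes the supply of 20. The fallback sets out from 13 and 14 and comes back at 20. Two equivalents of 13 are condensed with 14 (2,6-lutidine, CH2Cl2, −78 °C to rt) to the symmetrical 3,4-bis(aryloxy)cyclobut-3-ene-1,2-dione F1, whose two carbonyl groups are equivalent. Addition of 18 at −78 °C then gives the lithium alkoxide F2 and, after MeOTf, the 2,3-bis(aryloxy)-4-methoxy-4-(1-methoxyvinyl)cyclobutenone F3, with no site question. NaOMe (1 equiv) in THF/MeOH at −40 to 0 °C should exchange only the aryloxy group on C3, the β-carbon of the vinylogous ester, by conjugate addition–elimination, since the aryloxy group on C2 has no such pathway. This delivers 20 and returns one equivalent of 13 for re-use.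

Step 10. Copper insertion and ligand exchange at the doubly ortho-methoxylated C–Br bond may be too slow with the bulky ortho-aryloxy phenoxide, so that reductive debromination of 24 and recovery of 23 dominate. The fallback sets out from 23 and comes back at 25. The copper coupling is replaced by uncatalysed nucleophilic aromatic substitution of the cesium phenoxide of 23 on 4-fluoro-3,5-dimethoxybenzaldehyde (Cs2CO3, DMSO, 100 °C). The para-formyl group stabilises the Meisenheimer adduct and no metal has to enter a hindered carbon–halogen bond. No new compound arises on this way.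

Step 9. The ketene may be intercepted before electrocyclisation, for instance by acylation of the electron-rich ring D or by adventitious nucleophiles, or the enol ether of 20 may hydrolyse before it is heated. The fallback sets out from 13 and comes back at 23, bypassing steps 7 to 9. Copper coupling of 13 with 6 (CuI, picolinic acid, K3PO4, DMSO, 90 °C) gives the 2-(ArO)-3,4,5-trimethoxybenzaldehyde F4. mCPBA in CH2Cl2 converts it into the aryl formate F5, and methanolysis (K2CO3 cat., MeOH) gives 23. This is the ring E sequence of steps 3 and 4 applied once more.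

Further compounds
F1 | step 8 | 3,4-bis(ArO)cyclobut-3-ene-1,2-dione | O=C1C(=O)C(Oc2cc(OC)c(OC)c(Oc3cc(OC)c(OC)c(OC)c3Oc3cc(OC)c(Oc4cc(OC)c(OC)c(OC)c4)c(OC)c3)c2)=C1Oc1cc(OC)c(OC)c(Oc2cc(OC)c(OC)c(OC)c2Oc2cc(OC)c(Oc3cc(OC)c(OC)c(OC)c3)c(OC)c2)c1
F2 | step 8 | lithium 2,3-bis(ArO)-4-(1-methoxyvinyl)-1-oxocyclobut-2-en-4-olate (racemic) | [Li+].C=C(OC)C1([O-])C(Oc2cc(OC)c(OC)c(Oc3cc(OC)c(OC)c(OC)c3Oc3cc(OC)c(Oc4cc(OC)c(OC)c(OC)c4)c(OC)c3)c2)=C(Oc2cc(OC)c(OC)c(Oc3cc(OC)c(OC)c(OC)c3Oc3cc(OC)c(Oc4cc(OC)c(OC)c(OC)c4)c(OC)c3)c2)C1=O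
F3 | step 8 | racemic 2,3-bis(ArO)-4-methoxy-4-(1-methoxyvinyl)cyclobut-2-en-1-one | C=C(OC)C1(OC)C(Oc2cc(OC)c(OC)c(Oc3cc(OC)c(OC)c(OC)c3Oc3cc(OC)c(Oc4cc(OC)c(OC)c(OC)c4)c(OC)c3)c2)=C(Oc2cc(OC)c(OC)c(Oc3cc(OC)c(OC)c(OC)c3Oc3cc(OC)c(Oc4cc(OC)c(OC)c(OC)c4)c(OC)c3)c2)C1=O
F0 | step 10 | none | none
F4 | step 9 | 2-(ArO)-3,4,5-trimethoxybenzaldehyde | O=Cc1cc(OC)c(OC)c(OC)c1Oc1cc(OC)c(OC)c(Oc2cc(OC)c(OC)c(OC)c2Oc2cc(OC)c(Oc3cc(OC)c(OC)c(OC)c3)c(OC)c2)c1
F5 | step 9 | 2-(ArO)-3,4,5-trimethoxyphenyl formate | O=COc1cc(OC)c(OC)c(OC)c1Oc1cc(OC)c(OC)c(Oc2cc(OC)c(OC)c(OC)c2Oc2cc(OC)c(Oc3cc(OC)c(OC)c(OC)c3)c(OC)c2)c1
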